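**Direct plan and its weak points**

A direct plan would build the chain around an alkyne: propyne A1 would be doubly lithiated and alkylated in one pot, first with (11-bromoundecyloxy)(tert-butyl)dimethylsilane A2, then with 1-bromo-6-methylheptane A3.
Desilylation would give 20-methylhenicos-13-yn-1-ol A4, a carbodiimide esterification with 2,3-bis(benzyloxy)benzoic acid A5 would give 20-methylhenicos-13-ynyl 2,3-bis(benzyloxy)benzoate A6, and hydrogenation of A6 would finish.
Weak point a, the one-pot double alkylation of doubly lithiated A1 by A2 and A3: it would rest on site selectivity between two carbanion centres and on excess dianion and excess A3, and it would install a triple bond that the target does not contain.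
Weak point b, the protecting-group traffic: silylation and desilylation on the way from A2 to A4, and threefold benzylation, saponification and final debenzylation around A5, would form no bond of the target, yet would make up most of the operations.
Weak point c, the closing hydrogenation of A6: alkyne saturation and two hydrogenolyses would have to go to completion together on a waxy, poorly soluble ester at the very end, where partly reduced material would be hard to remove.

**Retrosynthetic overview of the new route**

The target is cut at O–C1 (alkylation of the free acid's carboxylate) and at C15–C16, inside the handle-free polymethylene run C2–C19 of the 20-methylhenicosyl chain.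
The C15–C16 cut joins two carbons of like polarity, both former α-carbons of carboxylic acids, by anodic decarboxylative radical coupling of 16-bromohexadecanoic acid (1) and 6-methylheptanoic acid (2).
The isopropyl end (C20, C21 and the branch methyl) arrives ready-made in 2; the bromide of 1 survives the electrolysis in bromide 3 and then serves as the electrophile toward 2,3-dihydroxybenzoic acid (4).
No ring is formed: the benzene ring is bought with 4.
The chain is born saturated (no alkyne, no hydrogenation), no dianion selectivity is needed, and the pKa gap between CO2H and the phenols replaces every protecting group.

Key step: step 1

Assumption: 16-bromohexadecanoic acid and isomerically pure 6-methylheptanoic acid are taken as catalogue compounds; the target is achiral, so no stereocentre has to be set.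

**Route**

Step 1
Reactants: 1 16-bromohexadecanoic acid; 2 6-methylheptanoic acid
Product: 3 1-bromo-20-methylhenicosane
Conditions: 1 (1 equiv), 2 (4 equiv), NaOMe (5 mol% of total acid), MeOH, 45–50 °C, undivided cell, smooth Pt anode, Pt cathode, constant current ca. 0.25 A cm−2, ca. 1.3 F per mol of acid, to a faintly alkaline end point; hexane extraction, bulb-to-bulb distillation, cold hexane filtration, SiO2 (hexane)
Reagents that add atoms: none
Why: This is a mixed (crossed) Kolbe electrolysis, an anodic decarboxylative radical–radical coupling: the carboxylates of 1 and 2, held on the Pt anode at high current density, are each oxidised by one electron, the acyloxy radicals lose CO2, and the primary radicals Br(CH2)15• and (CH3)2CH(CH2)4• combine at the electrode surface to form the C15–C16 bond, while protons are discharged to H2 at the cathode. The closest known reaction type is the crossed Kolbe coupling of an ω-bromoalkanoic acid with a second alkanoic acid in weakly acidic methanol. No ring is closed and no stereocentre is created. The step needs three selectivities: radical coupling rather than two-electron oxidation to a cation (Hofer–Moest path), which should hold because both radicals are primary and unbranched at the α-carbon (the C20 branch sits four carbons from the radical centre) and because smooth Pt, high current density and only 5% neutralisation are used; cross- rather than homo-coupling, which is statistical and is therefore steered by the fourfold excess of 2 so that most of 1 should end in 3; and survival of the C–Br bond, which is not oxidised at the anode, should not be reduced at Pt while protons are available, and is not displaced because the medium stays acidic until the end point. The two homodimers differ from 3 in volatility (2,11-dimethyldodecane, distilled off) and in solubility (1,30-dibromotriacontane, filtered from cold hexane), and any dibromide carried on would become a far more polar bis-catechol diester after step 2.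

Step 2
Reactants: 3 1-bromo-20-methylhenicosane; 4 2,3-dihydroxybenzoic acid
Product: 6 Gentiside A (20-methylhenicosyl 2,3-dihydroxybenzoate), via potassium 2,3-dihydroxybenzoate 5 (not isolated)
Conditions: 4 (1.5 equiv), KHCO3 (1.5 equiv), DMF, rt, Ar; then 3 (1 equiv), KI (10 mol%), 65 °C; dil. HCl/EtOAc; SiO2 (hexane/EtOAc)
Reagents that add atoms: none
Why: In this carboxylate O-alkylation (SN2 ester formation from an alkali carboxylate and a primary alkyl halide, with Finkelstein assistance by iodide), hydrogencarbonate used in no excess over 4 deprotonates only the CO2H (pKa about 3) and not the phenols (pKa about 10 and above), so the carboxylate should be the only competent nucleophile toward the unhindered primary bromide and the catechol stays free without protection.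

**Compound list**

1 | 16-bromohexadecanoic acid | OC(=O)CCCCCCCCCCCCCCCBr | starting material
2 | 6-methylheptanoic acid | CC(C)CCCCC(=O)O | starting material
3 | 1-bromo-20-methylhenicosane | CC(C)CCCCCCCCCCCCCCCCCCCBr | intermediate
4 | 2,3-dihydroxybenzoic acid | O=C(O)c1cccc(O)c1O | starting material
5 | potassium 2,3-dihydroxybenzoate | [K+].[O-]C(=O)c1cccc(O)c1O | intermediate (not isolated)
6 | Gentiside A, 20-methylhenicosyl 2,3-dihydroxybenzoate (achiral) | CC(C)CCCCCCCCCCCCCCCCCCCOC(=O)c1cccc(O)c1O | target

**Step count and risks**

Total step count: 2. Longest linear sequence: 2 steps (1 → 3 → 6). The route has only two steps, so both are ranked and a third cannot be named.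

Most likely to fail, first: step 1 (crossed Kolbe electrolysis). Three processes could go wrong. The radicals could be over-oxidised to cations and captured by methanol. The waxy products could coat the anode and lower the current efficiency. The statistical product set could resist separation. The fallback replaces the radical–radical coupling by a polar, copper-catalysed alkyl–alkyl coupling; it sets out from 1 and comes back at 3. 1-Bromo-4-methylpentane F1 (purchased) would be converted with Mg in THF into 4-methylpentylmagnesium bromide F2. Compound 1 in THF at −20 °C would be treated with F2 (2.5 equiv, the first equivalent forming the bromomagnesium carboxylate) and Li2CuCl4 (3 mol%). This copper-catalysed Grignard cross-coupling at the primary bromide should give 20-methylhenicosanoic acid F3 after acidic work-up. LiAlH4 in THF would reduce F3 to 20-methylhenicosan-1-ol F4, and CBr4/PPh3 in CH2Cl2 (Appel reaction) would return bromide 3.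

Second: step 2 (carboxylate alkylation). A phenolic oxygen could be alkylated once the carboxylate runs short, or the catechol could degrade oxidatively in warm DMF. The fallback changes to a redox condensation under neutral conditions, with an alcohol instead of a bromide as the chain partner; it sets out from 2 and 4 and comes back at 6. The electrolysis of step 1 would be run with 16-hydroxyhexadecanoic acid F5 (purchased) in place of 1. This should give 20-methylhenicosan-1-ol F4 directly, which is easily separated by polarity from the hydrocarbon dimer and from triacontane-1,30-diol. F4 would then be condensed with 4 under Mitsunobu conditions (PPh3, DIAD, THF, 0 °C → rt). No base is present and no phenoxide is formed, and the carboxylic acid, by far the most acidic pronucleophile, should be the only group alkylated by the alkoxyphosphonium ion.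

**Further compounds**

F1 | step 1 | 1-bromo-4-methylpentane (purchased) | CC(C)CCCBr
F2 | step 1 | 4-methylpentylmagnesium bromide | CC(C)CCC[Mg]Br
F3 | step 1 | 20-methylhenicosanoic acid | CC(C)CCCCCCCCCCCCCCCCCCC(=O)O
F4 | step 1 | 20-methylhenicosan-1-ol | CC(C)CCCCCCCCCCCCCCCCCCCO
F5 | step 2 | 16-hydroxyhexadecanoic acid (purchased) | OC(=O)CCCCCCCCCCCCCCCO
A1 | direct plan | propyne | CC#C
A2 | direct plan | (11-bromoundecyloxy)(tert-butyl)dimethylsilane | CC(C)(C)[Si](C)(C)OCCCCCCCCCCCBr
A3 | direct plan | 1-bromo-6-methylheptane | CC(C)CCCCCBr
A4 | direct plan | 20-methylhenicos-13-yn-1-ol | CC(C)CCCCCC#CCCCCCCCCCCCCO
A5 | direct plan | 2,3-bis(benzyloxy)benzoic acid | O=C(O)c1cccc(OCc2ccccc2)c1OCc1ccccc1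
A6 | direct plan | 20-methylhenicos-13-ynyl 2,3-bis(benzyloxy)benzoate | CC(C)CCCCCC#CCCCCCCCCCCCCOC(=O)c1cccc(OCc2ccccc2)c1OCc1ccccc1
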